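**Retrosynthetic overview**
1. The target comes from a ring A/ring B decalin ketone by C9 ketone reduction, acetylation at O2 and O9, and release of O14; ring A is closed late by ring-closing metathesis at C3=C4.
2. The metathesis precursor is made in one copper-catalysed step from a ring B enone (fragment 1), an isopropenyl Grignard reagent, an α-silyloxy aldehyde (fragment 2) and isovaleryl chloride. This step forms C4–C5 and the quaternary C10–C1 bond and sets C5, C10 and C1.
3. Fragment 1 comes from cyclohex-2-en-1-one by rhodium-catalysed asymmetric alkenylation (C7), regioselective regeneration of the enone, and Baylis–Hillman hydroxymethylation (C14).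
4. Fragment 2 comes from (R)-glycidol; its stereocentre becomes C2 and a methylide homologation supplies the vinyl group used in the metathesis.
5. Ring order: ring B is present from the start; ring A is formed on it in step 12.

Assumption: the SMILES is read as drawn, which is (1R,2S,5R,7S,9S,10S) in eudesmane numbering (C14 = CH2O carbon on C10, C15 = methyl on C4); this numbering is used for all carbons below (TBS = tert-butyldimethylsilyl, TES = triethylsilyl, PMB = 4-methoxybenzyl).

**Fragment 1 (ring B enone)**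

Step 1
Reactants: 1 cyclohex-2-en-1-one; 2 potassium trifluoro(prop-1-en-2-yl)borate
Product: 3 (S)-3-(prop-1-en-2-yl)cyclohexan-1-one
Conditions: [Rh(cod)2]PF6 (3 mol%), (S)-BINAP (3.3 mol%), toluene/H2O 4:1, 105 °C
Reagents that add atoms: none
Why: Hayashi–Miyaura rhodium-catalysed asymmetric 1,4-addition: the (S)-BINAP–monovalent rhodium isopropenyl species inserts the enone on one enantioface and protonolysis of the oxa-π-allyl rhodium gives the ketone, setting C7 as (S).

Step 2
Reactants: 3 (S)-3-(prop-1-en-2-yl)cyclohexan-1-one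
Product: 4 trimethyl{[(5S)-5-(prop-1-en-2-yl)cyclohex-1-en-1-yl]oxy}silane
Conditions: LiN(i-Pr)2, Me3SiCl (in situ quench), THF, −78 °C
Reagents that add atoms: chlorotrimethylsilane, C[Si](C)(C)Cl
Why: Kinetic enol silylation: the hindered amide deprotonates the α-CH2 remote from the branched C7 substituent (C10) and the enolate is silylated before it can equilibrate (about 6:1 expected); C7 is not touched.

Step 3
Reactants: 4 trimethyl{[(5S)-5-(prop-1-en-2-yl)cyclohex-1-en-1-yl]oxy}silane
Product: 5 (S)-5-(prop-1-en-2-yl)cyclohex-2-en-1-one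
Conditions: Pd(OAc)2 (10 mol%), O2 (1 atm), DMSO, 25 °C
Reagents that add atoms: none
Why: Saegusa–Ito oxidation (aerobic catalytic variant): divalent palladium forms the oxa-π-allyl complex of the enol ether and β-hydride elimination places the double bond at C10=C5, while any minor regioisomer becomes a conjugated dienone that is removed by chromatography.

Step 4
Reactants: 5 (S)-5-(prop-1-en-2-yl)cyclohex-2-en-1-one; 6 formaldehyde
Product: 7 (S)-2-(hydroxymethyl)-5-(prop-1-en-2-yl)cyclohex-2-en-1-one
Conditions: 37% aq. HCHO, DMAP (20 mol%), THF, 25 °C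
Reagents that add atoms: none
Why: Morita–Baylis–Hillman reaction: DMAP adds to C5, the resulting enolate is hydroxymethylated at C10 and DMAP is expelled, which installs C14 without touching C7.

Step 5
Reactants: 7 (S)-2-(hydroxymethyl)-5-(prop-1-en-2-yl)cyclohex-2-en-1-one
Product: 8 (S)-2-{[(tert-butyldimethylsilyl)oxy]methyl}-5-(prop-1-en-2-yl)cyclohex-2-en-1-one
Conditions: TBSCl, imidazole, CH2Cl2, 0 → 25 °C
Reagents that add atoms: tert-butyldimethylsilyl chloride, CC(C)(C)[Si](C)(C)Cl
Why: Standard silylation of the primary allylic alcohol gives an ether that withstands the organometallic step and leaves the enone untouched.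

**Fragment 2 (aldehyde)**

Step 6
Reactants: 9 (R)-glycidol
Product: 10 (S)-2-{[(4-methoxybenzyl)oxy]methyl}oxirane
Conditions: NaH, 4-methoxybenzyl chloride, n-Bu4NI (cat.), DMF, 0 °C
Reagents that add atoms: 4-methoxybenzyl chloride, COc1ccc(CCl)cc1
Why: Williamson etherification of the primary alkoxide at 0 °C; the stereocentre is not involved and only its descriptor changes (R to S) through the priority switch.

Step 7
Reactants: 10 (S)-2-{[(4-methoxybenzyl)oxy]methyl}oxirane
Product: 11 (S)-1-[(4-methoxybenzyl)oxy]but-3-en-2-ol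
Conditions: Me3S+ I− (3 equiv), n-BuLi (2.9 equiv), THF, −10 → 25 °C
Reagents that add atoms: trimethylsulfonium iodide, C[S+](C)C.[I-]
Why: Epoxide-to-allylic-alcohol homologation with dimethylsulfonium methylide: the ylide opens the terminal epoxide carbon and a second equivalent induces loss of dimethyl sulfide from the betaine, so the carbinol stereocentre (later C2) is retained.

Step 8
Reactants: 11 (S)-1-[(4-methoxybenzyl)oxy]but-3-en-2-ol
Product: 12 triethyl({(2S)-1-[(4-methoxybenzyl)oxy]but-3-en-2-yl}oxy)silane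
Conditions: Et3SiCl, imidazole, CH2Cl2, 0 °C
Reagents that add atoms: chlorotriethylsilane, CC[Si](CC)(CC)Cl
Why: Silylation of the secondary alcohol; the non-chelating TES group enforces Felkin–Anh addition in step 11 and can be removed selectively in step 13.

Step 9
Reactants: 12 triethyl({(2S)-1-[(4-methoxybenzyl)oxy]but-3-en-2-yl}oxy)silane
Product: 13 (S)-2-[(triethylsilyl)oxy]but-3-en-1-ol
Conditions: DDQ, CH2Cl2/pH 7 buffer 10:1, 0 °C
Reagents that add atoms: none
Why: Oxidative PMB cleavage by DDQ (benzylic hydride abstraction, hydrolysis of the oxocarbenium ion) under buffered conditions that leave the silyl ether and the alkene alone.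

Step 10
Reactants: 13 (S)-2-[(triethylsilyl)oxy]but-3-en-1-ol
Product: 14 (S)-2-[(triethylsilyl)oxy]but-3-enal
Conditions: Dess–Martin periodinane, CH2Cl2, 0 → 25 °C; used at once
Reagents that add atoms: none
Why: Dess–Martin oxidation under near-neutral conditions stops at the aldehyde and avoids epimerisation or conjugation of the α-silyloxy β,γ-unsaturated aldehyde.

**Union and end-game**

Step 11
Reactants: 8 (S)-2-{[(tert-butyldimethylsilyl)oxy]methyl}-5-(prop-1-en-2-yl)cyclohex-2-en-1-one; 15 isopropenylmagnesium bromide; 14 (S)-2-[(triethylsilyl)oxy]but-3-enal; 16 3-methylbutanoyl chloride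
Product: 19 (1R,2S)-1-[(1R,2R,4S)-1-{[(tert-butyldimethylsilyl)oxy]methyl}-6-oxo-2,4-di(prop-1-en-2-yl)cyclohexyl]-2-[(triethylsilyl)oxy]but-3-en-1-yl 3-methylbutanoate, via bromomagnesium enolate 17 (not isolated), via bromomagnesium aldolate 18 (not isolated)
Conditions: CuBr·SMe2 (10 mol%), LiCl (20 mol%), 15 (1.2 equiv, slow addition), THF, −78 → −40 °C; 14 (1.5 equiv), −78 °C; 16 (3 equiv), DMAP (1.5 equiv), −78 → −30 °C
Reagents that add atoms: none
Why: Proposed new method: a copper-catalysed alkenylative aldol–acylation cascade in which the isopropenyl cuprate from 15 and monovalent copper adds 1,4 to 8 trans to the C7 isopropenyl group (trans-3,5 rule for 5-substituted cyclohexenones), transmetalation to magnesium frees the catalyst and leaves the regiodefined tetrasubstituted enolate 17, this attacks 14 through a closed Zimmerman–Traxler chair anti to the new pseudoaxial C5 substituent (C10 quaternary, C1 trans to C4) with matched Felkin–Anh control from the non-chelating C2 silyloxy group (O1 anti to O2), and aldolate 18, which cannot eliminate because C10 is quaternary, is acylated before retro-aldol or silyl migration; the closest known reaction type is the copper-catalysed Grignard conjugate addition with enolate trapping by an aldehyde (three-component coupling), not yet shown for α-(silyloxymethyl) enones giving α-quaternary aldols or with in situ O-acylation.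

Step 12
Reactants: 19 (1R,2S)-1-[(1R,2R,4S)-1-{[(tert-butyldimethylsilyl)oxy]methyl}-6-oxo-2,4-di(prop-1-en-2-yl)cyclohexyl]-2-[(triethylsilyl)oxy]but-3-en-1-yl 3-methylbutanoate
Product: 20 (1R,2S,5R,7S,10R)-14-[(tert-butyldimethylsilyl)oxy]-9-oxo-2-[(triethylsilyl)oxy]eudesma-3,11-dien-1-yl 3-methylbutanoate
Conditions: second-generation Grubbs catalyst RuCl2(H2IMes)(PCy3)(=CHPh) (10 mol%), toluene (2 mM), 80 °C
Reagents that add atoms: none
Why: Ring-closing metathesis: the ruthenium alkylidene loads on the monosubstituted C3 vinyl group and closes onto the C5 isopropenyl group to give six-membered ring A with the trisubstituted C3=C4 bond and the trans ring fusion already fixed at C5/C10, the C7 isopropenyl group being able to close only a bridged eight-membered ring.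

Step 13
Reactants: 20 (1R,2S,5R,7S,10R)-14-[(tert-butyldimethylsilyl)oxy]-9-oxo-2-[(triethylsilyl)oxy]eudesma-3,11-dien-1-yl 3-methylbutanoate
Product: 22 (1R,2S,5R,7S,9S,10S)-14-[(tert-butyldimethylsilyl)oxy]-2,9-dihydroxyeudesma-3,11-dien-1-yl 3-methylbutanoate, via 9-hydroxy triethylsilyl ether 21 (not isolated)
Conditions: Li(s-Bu)3BH, THF, −78 °C; then AcOH/H2O 3:1, −78 → 25 °C
Reagents that add atoms: none
Why: Diastereoselective ketone reduction with a bulky borohydride, then acid desilylation in the same flask: the axial C7 isopropenyl group blocks the axial trajectory on its face, so hydride arrives equatorially from the opposite face and gives the axial C9 alcohol (9S) cis to that group and trans to C14, and aqueous acetic acid then cleaves the secondary TES ether but not the primary TBS ether.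

Step 14
Reactants: 22 (1R,2S,5R,7S,9S,10S)-14-[(tert-butyldimethylsilyl)oxy]-2,9-dihydroxyeudesma-3,11-dien-1-yl 3-methylbutanoate; 23 acetic anhydride
Product: 24 (1R,2S,5R,7S,9S,10S)-2,9-diacetoxy-14-[(tert-butyldimethylsilyl)oxy]eudesma-3,11-dien-1-yl 3-methylbutanoate
Conditions: Ac2O (10 equiv), DMAP (1 equiv), Et3N, CH2Cl2, 25 → 40 °C
Reagents that add atoms: none
Why: DMAP-catalysed acyl transfer to the two secondary hydroxyl groups, the allylic C2–OH reacting fast (before any acyl migration) and the hindered axial C9–OH on warming; no stereocentre changes.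

Step 15
Reactants: 24 (1R,2S,5R,7S,9S,10S)-2,9-diacetoxy-14-[(tert-butyldimethylsilyl)oxy]eudesma-3,11-dien-1-yl 3-methylbutanoate
Product: 25 (1R,2S,5R,7S,9S,10S)-2,9-diacetoxy-14-hydroxyeudesma-3,11-dien-1-yl 3-methylbutanoate (CNP0257109.1)
Conditions: HF·pyridine, pyridine, THF, 0 → 25 °C
Reagents that add atoms: none
Why: Fluoride-mediated desilylation under buffered acidic conditions frees the C14 hydroxyl without ester cleavage or acyl migration.

**Compound list**
1 | cyclohex-2-en-1-one | O=C1C=CCCC1 | starting material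
2 | potassium trifluoro(prop-1-en-2-yl)borate | C=C(C)[B-](F)(F)F.[K+] | starting material
3 | (S)-3-(prop-1-en-2-yl)cyclohexan-1-one | C=C(C)[C@@H]1CC(=O)CCC1 | intermediate
4 | trimethyl{[(5S)-5-(prop-1-en-2-yl)cyclohex-1-en-1-yl]oxy}silane | C=C(C)[C@@H]1CC(O[Si](C)(C)C)=CCC1 | intermediate
5 | (S)-5-(prop-1-en-2-yl)cyclohex-2-en-1-one | C=C(C)[C@@H]1CC(=O)C=CC1 | intermediate
6 | formaldehyde | C=O | starting material
7 | (S)-2-(hydroxymethyl)-5-(prop-1-en-2-yl)cyclohex-2-en-1-one | C=C(C)[C@@H]1CC(=O)C(CO)=CC1 | intermediate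
8 | (S)-2-{[(tert-butyldimethylsilyl)oxy]methyl}-5-(prop-1-en-2-yl)cyclohex-2-en-1-one | C=C(C)[C@@H]1CC(=O)C(CO[Si](C)(C)C(C)(C)C)=CC1 | intermediate
9 | (R)-glycidol | C1[C@H](O1)CO | starting material
10 | (S)-2-{[(4-methoxybenzyl)oxy]methyl}oxirane | C1[C@H](O1)COCc2ccc(OC)cc2 | intermediate
11 | (S)-1-[(4-methoxybenzyl)oxy]but-3-en-2-ol | C=C[C@H](O)COCc1ccc(OC)cc1 | intermediate
12 | triethyl({(2S)-1-[(4-methoxybenzyl)oxy]but-3-en-2-yl}oxy)silane | C=C[C@H](O[Si](CC)(CC)CC)COCc1ccc(OC)cc1 | intermediate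
13 | (S)-2-[(triethylsilyl)oxy]but-3-en-1-ol | C=C[C@H](O[Si](CC)(CC)CC)CO | intermediate
14 | (S)-2-[(triethylsilyl)oxy]but-3-enal | C=C[C@H](O[Si](CC)(CC)CC)C=O | intermediate
15 | isopropenylmagnesium bromide | C=C(C)[Mg]Br | starting material
16 | 3-methylbutanoyl chloride | CC(C)CC(=O)Cl | starting material
17 | bromomagnesium (3R,5S)-2-{[(tert-butyldimethylsilyl)oxy]methyl}-3,5-di(prop-1-en-2-yl)cyclohex-1-en-1-olate | C=C(C)[C@@H]1CC(O[Mg]Br)=C(CO[Si](C)(C)C(C)(C)C)[C@H](C1)C(C)=C | intermediate
18 | bromomagnesium (1R,2S)-1-[(1R,2R,4S)-1-{[(tert-butyldimethylsilyl)oxy]methyl}-6-oxo-2,4-di(prop-1-en-2-yl)cyclohexyl]-2-[(triethylsilyl)oxy]but-3-en-1-olate | C=C(C)[C@@H]1CC(=O)[C@@]([C@@H](O[Mg]Br)[C@@H](O[Si](CC)(CC)CC)C=C)(CO[Si](C)(C)C(C)(C)C)[C@H](C1)C(C)=C | intermediate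
19 | (1R,2S)-1-[(1R,2R,4S)-1-{[(tert-butyldimethylsilyl)oxy]methyl}-6-oxo-2,4-di(prop-1-en-2-yl)cyclohexyl]-2-[(triethylsilyl)oxy]but-3-en-1-yl 3-methylbutanoate | C=C(C)[C@@H]1CC(=O)[C@@]([C@@H](OC(=O)CC(C)C)[C@@H](O[Si](CC)(CC)CC)C=C)(CO[Si](C)(C)C(C)(C)C)[C@H](C1)C(C)=C | intermediate
20 | (1R,2S,5R,7S,10R)-14-[(tert-butyldimethylsilyl)oxy]-9-oxo-2-[(triethylsilyl)oxy]eudesma-3,11-dien-1-yl 3-methylbutanoate | C=C(C)[C@@H]1CC(=O)[C@@]2(CO[Si](C)(C)C(C)(C)C)[C@H](C1)C(C)=C[C@H](O[Si](CC)(CC)CC)[C@@H]2OC(=O)CC(C)C | intermediate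
21 | (1R,2S,5R,7S,9S,10S)-14-[(tert-butyldimethylsilyl)oxy]-9-hydroxy-2-[(triethylsilyl)oxy]eudesma-3,11-dien-1-yl 3-methylbutanoate | C=C(C)[C@@H]1C[C@H](O)[C@@]2(CO[Si](C)(C)C(C)(C)C)[C@H](C1)C(C)=C[C@H](O[Si](CC)(CC)CC)[C@@H]2OC(=O)CC(C)C | intermediate
22 | (1R,2S,5R,7S,9S,10S)-14-[(tert-butyldimethylsilyl)oxy]-2,9-dihydroxyeudesma-3,11-dien-1-yl 3-methylbutanoate | C=C(C)[C@@H]1C[C@H](O)[C@@]2(CO[Si](C)(C)C(C)(C)C)[C@H](C1)C(C)=C[C@H](O)[C@@H]2OC(=O)CC(C)C | intermediate
23 | acetic anhydride | CC(=O)OC(C)=O | starting material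
24 | (1R,2S,5R,7S,9S,10S)-2,9-diacetoxy-14-[(tert-butyldimethylsilyl)oxy]eudesma-3,11-dien-1-yl 3-methylbutanoate | C=C(C)[C@@H]1C[C@H](OC(C)=O)[C@@]2(CO[Si](C)(C)C(C)(C)C)[C@H](C1)C(C)=C[C@H](OC(C)=O)[C@@H]2OC(=O)CC(C)C | intermediate
25 | (1R,2S,5R,7S,9S,10S)-2,9-diacetoxy-14-hydroxyeudesma-3,11-dien-1-yl 3-methylbutanoate (CNP0257109.1) | C=C(C)[C@@H]1C[C@H](OC(C)=O)[C@@]2(CO)[C@H](C1)C(C)=C[C@H](OC(C)=O)[C@@H]2OC(=O)CC(C)C | target

**Step count and risks**
Total step count: 15. Longest linear sequence: 10 steps (1–5, then 11–15; the sequence 6–10, then 11–15 is equally long).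

Step 11 (the proposed new step) is the most likely to fail. The hindered tetrasubstituted enolate may add slowly, may deprotonate aldehyde 14, or may be O-acylated before the aldol. The fallback uses known chemistry only, sets out from 8 and comes back at 19. Silyl-accelerated copper-catalysed conjugate addition of 15 to 8 (CuI 10 mol%, Me3SiCl, THF, −78 °C, non-aqueous work-up) gives trimethylsilyl enol ether F1. A Mukaiyama aldol addition of F1 to 14 (BF3·OEt2, CH2Cl2, −78 °C, open transition state with Felkin–Anh control) gives β-hydroxy ketone F2. Acylation of F2 with 16 (pyridine, DMAP, CH2Cl2, 0 °C) gives 19.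

Step 13 is the second risk. The C9 ketone is flanked by the quaternary C10 carrying an axial CH2OTBS group, so the facial preference of even a bulky hydride is not certain. The fallback replaces steric control by hydroxyl-directed delivery; it sets out from 20 and comes back at 22. HF·pyridine (THF/pyridine, 25 °C) removes both silyl groups and gives keto diol F3. Me4NBH(OAc)3 (MeCN/AcOH, −30 °C, Evans–Saksena reduction) binds to the C14 hydroxyl and delivers hydride to C9 from the C14 face, giving triol F4 with the C9 hydroxyl trans to C14. TBSCl (1.1 equiv, imidazole, CH2Cl2, −20 °C) then silylates only the primary C14 hydroxyl and gives 22.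

Step 2 is the third risk. Kinetic deprotonation of a 3-substituted cyclohexanone may give too much of the wrong enol ether. The fallback fixes the regiochemistry before the stereocentre is made; it sets out from 1 and comes back at 5. The kinetic enolate of 1 (LiN(i-Pr)2, THF, −78 °C) is sulfenylated at C6 with diphenyl disulfide to give racemic 6-(phenylsulfanyl)cyclohex-2-en-1-one F5. Catalyst-controlled addition of 2 under the step 1 conditions gives (5S)-2-(phenylsulfanyl)-5-(prop-1-en-2-yl)cyclohexan-1-one F6 as a mixture of epimers at the sulfur-bearing carbon. NaIO4 (MeOH/H2O, 0 °C) gives the (5S)-2-(phenylsulfinyl)-5-(prop-1-en-2-yl)cyclohexan-1-one F7, and its thermal syn-elimination (toluene, CaCO3, 110 °C) can only run towards the ring CH2, so both epimers converge on 5.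

**Further compounds**
F1 | step 11 | {[(3R,5S)-2-{[(tert-butyldimethylsilyl)oxy]methyl}-3,5-di(prop-1-en-2-yl)cyclohex-1-en-1-yl]oxy}trimethylsilane | C=C(C)[C@@H]1CC(O[Si](C)(C)C)=C(CO[Si](C)(C)C(C)(C)C)[C@H](C1)C(C)=C
F2 | step 11 | (2R,3R,5S)-2-{[(tert-butyldimethylsilyl)oxy]methyl}-2-{(1R,2S)-1-hydroxy-2-[(triethylsilyl)oxy]but-3-en-1-yl}-3,5-di(prop-1-en-2-yl)cyclohexan-1-one | C=C(C)[C@@H]1CC(=O)[C@@]([C@@H](O)[C@@H](O[Si](CC)(CC)CC)C=C)(CO[Si](C)(C)C(C)(C)C)[C@H](C1)C(C)=C
F3 | step 13 | (1R,2S,5R,7S,10R)-2,14-dihydroxy-9-oxoeudesma-3,11-dien-1-yl 3-methylbutanoate | C=C(C)[C@@H]1CC(=O)[C@@]2(CO)[C@H](C1)C(C)=C[C@H](O)[C@@H]2OC(=O)CC(C)C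
F4 | step 13 | (1R,2S,5R,7S,9S,10S)-2,9,14-trihydroxyeudesma-3,11-dien-1-yl 3-methylbutanoate | C=C(C)[C@@H]1C[C@H](O)[C@@]2(CO)[C@H](C1)C(C)=C[C@H](O)[C@@H]2OC(=O)CC(C)C
F5 | step 2 | 6-(phenylsulfanyl)cyclohex-2-en-1-one (racemic) | O=C1C=CCCC1Sc2ccccc2
F6 | step 2 | (5S)-2-(phenylsulfanyl)-5-(prop-1-en-2-yl)cyclohexan-1-one (both epimers at C2) | C=C(C)[C@@H]1CC(=O)C(Sc2ccccc2)CC1
F7 | step 2 | (5S)-2-(phenylsulfinyl)-5-(prop-1-en-2-yl)cyclohexan-1-one (mixture at C2 and sulfur) | C=C(C)[C@@H]1CC(=O)C(S(=O)c2ccccc2)CC1
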